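**Assumption:** 1 and 7 are taken as catalogue compounds, and the carbinol carbon of the target SMILES is read as (R) (chroman C3).

## Retrosynthetic overview

- Target 9 ⇐ Claisen–Schmidt condensation of chromanyl methyl ketone 6 with aldehyde 7, both MOM groups removed in the same pot (ring B and the enone come last).
- 6 ⇐ ortho-prenyl phenol 4 by phenol-directed asymmetric epoxidation and 6-endo C–O closure at the tertiary carbon; this one step makes the pyran ring and the C3 stereocentre.
- 4 ⇐ 2 by ortho C-prenylation; 2 ⇐ 1 by selective 4-O-MOM protection, so that only the chelated 2-OH can close the ring.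
- Ring order: ring A is bought in, the pyran ring is formed in step 3, ring B is attached in step 4.

## Route

**Step 1**
Reactants: 1 1-(2,4-dihydroxy-6-methoxyphenyl)ethan-1-one
Product: 2 1-[2-hydroxy-6-methoxy-4-(methoxymethoxy)phenyl]ethan-1-one
Conditions: MOMCl (1.05 equiv), K2CO3 (1.1 equiv), acetone, 0 °C to rt
Reagents that add atoms: chloromethyl methyl ether (MOMCl), COCCl
Why: Williamson-type O-alkylation (MOM protection) takes only the free 4-OH, because the 2-OH is tied up in a hydrogen bond to the acetyl carbonyl and is far less acidic and nucleophilic.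

**Step 2**
Reactants: 2 1-[2-hydroxy-6-methoxy-4-(methoxymethoxy)phenyl]ethan-1-one; 3 1-bromo-3-methylbut-2-ene (prenyl bromide)
Product: 4 1-[2-hydroxy-6-methoxy-4-(methoxymethoxy)-3-(3-methylbut-2-en-1-yl)phenyl]ethan-1-one
Conditions: NaH (1.05 equiv), PhMe, 0 °C to rt; then 3 (1.2 equiv), rt to 45 °C
Reagents that add atoms: none
Why: Ortho C-alkylation of a sodium phenoxide in a non-polar solvent: the tight, carbonyl-chelated ion pair shields oxygen and delivers the primary allylic bromide (SN2, linear prenyl kept) to C3, the only free ortho carbon and one activated by three oxygens; a moderate yield with some O-prenyl ether is expected.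

**Step 3**
Reactants: 4 1-[2-hydroxy-6-methoxy-4-(methoxymethoxy)-3-(3-methylbut-2-en-1-yl)phenyl]ethan-1-one
Product: 6 1-[(3R)-3-hydroxy-7-methoxy-5-(methoxymethoxy)-2,2-dimethyl-3,4-dihydro-2H-chromen-8-yl]ethan-1-one, via (R)-epoxide 5 (not isolated)
Conditions: Hf(OtBu)4 (10 mol%), BHA ligand [trans-N,N′-dihydroxy-N,N′-bis(2,2-diphenylacetyl)cyclohexane-1,2-diamine, 12 mol%, its enantiomer chosen for the (R)-epoxide], DMPU (20 mol%), cumene hydroperoxide (1.5 equiv), 4 Å MS, PhMe, 0 °C; then CSA (20 mol%), CH2Cl2, 0 °C
Reagents that add atoms: cumene hydroperoxide, CC(C)(OO)c1ccccc1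
Why: Proposed new method: 4 is a phenolic bishomoallylic "alcohol" (ArO–H three carbons from the prenyl C=C) whose 2-oxido/acetyl chelate should bind tetravalent hafnium carrying the C2-symmetric bishydroxamate, a large ion that can still hold an η2-cumylperoxide; the peroxide then passes its distal oxygen intramolecularly to the Re face of the prenyl CH= carbon (the face the ligand enantiomer is chosen to expose; the sense has no precedent on a phenol and must be verified) to give (R)-epoxide 5, and acid-promoted Markovnikov (6-endo) attack of the same phenolic oxygen at the tertiary epoxide carbon forms the O1–C2 bond and the pyran ring while the secondary C–O bond, and so the (R) centre, is untouched; the closest known reaction types are the hafnium- or zirconium–bishydroxamic acid hydroxyl-directed asymmetric epoxidation of aliphatic bishomoallylic alcohols and the achiral VO(acac)2/tBuOOH epoxidation–cyclization of 2-alkenylphenols, neither shown enantioselectively on a phenol.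

**Step 4**
Reactants: 6 1-[(3R)-3-hydroxy-7-methoxy-5-(methoxymethoxy)-2,2-dimethyl-3,4-dihydro-2H-chromen-8-yl]ethan-1-one; 7 4-(methoxymethoxy)benzaldehyde
Product: 9 (2E)-1-[(3R)-3,5-dihydroxy-7-methoxy-2,2-dimethyl-3,4-dihydro-2H-chromen-8-yl]-3-(4-hydroxyphenyl)prop-2-en-1-one (target CNP0122093.3), via bis-MOM chalcone 8 (not isolated)
Conditions: KOH (10 equiv), MeOH, 50 °C; then conc. HCl to pH 1, MeOH, 50 °C
Reagents that add atoms: none
Why: Claisen–Schmidt aldol condensation (E1cB) of a 2,6-dialkoxyacetophenone with a para-alkoxybenzaldehyde gives the thermodynamically favoured E-enone, and acid-catalysed acetal exchange in methanol then removes both MOM groups; the C3 carbinol is neither enolizable nor ionizable, so it is not scrambled.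

## Compound list

1 | 1-(2,4-dihydroxy-6-methoxyphenyl)ethan-1-one (2′,4′-dihydroxy-6′-methoxyacetophenone) | CC(=O)c1c(O)cc(O)cc1OC | starting material
2 | 1-[2-hydroxy-6-methoxy-4-(methoxymethoxy)phenyl]ethan-1-one | CC(=O)c1c(O)cc(OCOC)cc1OC | intermediate
3 | 1-bromo-3-methylbut-2-ene (prenyl bromide) | CC(C)=CCBr | starting material
4 | 1-[2-hydroxy-6-methoxy-4-(methoxymethoxy)-3-(3-methylbut-2-en-1-yl)phenyl]ethan-1-one | CC(=O)c1c(O)c(CC=C(C)C)c(OCOC)cc1OC | intermediate
5 | 1-[3-{[(2R)-3,3-dimethyloxiran-2-yl]methyl}-2-hydroxy-6-methoxy-4-(methoxymethoxy)phenyl]ethan-1-one | CC(=O)c1c(O)c(C[C@H]2OC2(C)C)c(OCOC)cc1OC | intermediate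
6 | 1-[(3R)-3-hydroxy-7-methoxy-5-(methoxymethoxy)-2,2-dimethyl-3,4-dihydro-2H-chromen-8-yl]ethan-1-one | COc1cc(OCOC)c2c(c1C(C)=O)OC(C)(C)[C@H](O)C2 | intermediate
7 | 4-(methoxymethoxy)benzaldehyde | COCOc1ccc(C=O)cc1 | starting material
8 | (2E)-1-[(3R)-3-hydroxy-7-methoxy-5-(methoxymethoxy)-2,2-dimethyl-3,4-dihydro-2H-chromen-8-yl]-3-[4-(methoxymethoxy)phenyl]prop-2-en-1-one | COc1cc(OCOC)c2c(c1C(=O)/C=C/c1ccc(OCOC)cc1)OC(C)(C)[C@H](O)C2 | intermediate
9 | (2E)-1-[(3R)-3,5-dihydroxy-7-methoxy-2,2-dimethyl-3,4-dihydro-2H-chromen-8-yl]-3-(4-hydroxyphenyl)prop-2-en-1-one | COc1cc(O)c2c(c1C(=O)/C=C/c1ccc(O)cc1)OC(C)(C)[C@H](O)C2 | target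

## Step count

Total steps: 4. Longest linear sequence: 4 (1 → 2 → 4 → 6 → 9).

## Steps most likely to fail

**Step 3 (the proposed new step).** The acetyl/phenoxide chelate may block the hafnium centre, the sense and level of induction on a phenol are unknown, and 5-exo closure to the dihydrobenzofuran isomer can compete. The fallback uses known chemistry and sets out from 4. Shi asymmetric epoxidation with the D-fructose-derived ketone (KHSO5, NaHCO3 buffer near pH 8 so that the chelated phenol stays protonated, MeCN/dimethoxymethane/aq. Na2(EDTA), 0 °C) is reagent-controlled and gives the (R)-epoxide 5, which is isolated this time. Catalytic CSA in CH2Cl2 at −20 °C then closes it 6-endo, and the route is rejoined at 6. This fallback makes no compound outside the list (F0).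

**Step 2.** Phenoxide C-alkylation may give mainly the O-prenyl ether or some C5 isomer. The fallback sets out from 2 and changes the approach from prenylation to chromene formation. Condensation of 2 with 3-methylbut-2-enal (ethylenediammonium diacetate cat., PhMe, reflux) proceeds by C3 attack, dehydration to the ortho-quinone methide and oxa-6π electrocyclization, which can only involve the free 2-OH. It gives 1-[7-methoxy-5-(methoxymethoxy)-2,2-dimethyl-2H-chromen-8-yl]ethan-1-one F1. Jacobsen–Katsuki epoxidation with (R,R)-[N,N′-bis(3,5-di-tert-butylsalicylidene)-1,2-cyclohexanediaminato]manganese chloride (a trivalent manganese salen complex; mCPBA, NMO, CH2Cl2, −78 °C) gives 1-[(3R,4R)-3,4-epoxy-7-methoxy-5-(methoxymethoxy)-2,2-dimethyl-3,4-dihydro-2H-chromen-8-yl]ethan-1-one F2. Hydrogenolysis of the benzylic C4–O bond (H2, Pd/C, EtOAc, rt) leaves the C3–O bond and its (R) configuration intact. The route is rejoined at 6, bypassing 4 and 5.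

**Step 4.** The hindered, twisted 2,6-dialkoxy ketone may condense slowly under equilibrium conditions. The fallback sets out from 6 and 7 and uses a kinetically controlled directed aldol instead. LiN(SiMe3)2 (2.2 equiv, THF, −78 °C) forms the alkoxide/enolate dianion of 6, and addition of 7 followed by an AcOH quench gives 3-hydroxy-1-[(3R)-3-hydroxy-7-methoxy-5-(methoxymethoxy)-2,2-dimethyl-3,4-dihydro-2H-chromen-8-yl]-3-[4-(methoxymethoxy)phenyl]propan-1-one F3 as a mixture of epimers at the new carbinol. Conc. HCl in MeOH at 50 °C then dehydrates the benzylic carbinol to the E-enone and removes both MOM groups, rejoining the route at 9.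

## Further compounds

F1 | step 2 | 1-[7-methoxy-5-(methoxymethoxy)-2,2-dimethyl-2H-chromen-8-yl]ethan-1-one | COc1cc(OCOC)c2c(c1C(C)=O)OC(C)(C)C=C2
F2 | step 2 | 1-[(3R,4R)-3,4-epoxy-7-methoxy-5-(methoxymethoxy)-2,2-dimethyl-3,4-dihydro-2H-chromen-8-yl]ethan-1-one | CC(=O)c1c(OC)cc(OCOC)c2c1OC(C)(C)[C@@H]3O[C@H]23
F0 | step 3 | none | none
F3 | step 4 | 3-hydroxy-1-[(3R)-3-hydroxy-7-methoxy-5-(methoxymethoxy)-2,2-dimethyl-3,4-dihydro-2H-chromen-8-yl]-3-[4-(methoxymethoxy)phenyl]propan-1-one (epimer mixture at the new carbinol) | COc1cc(OCOC)c2c(c1C(=O)CC(O)c1ccc(OCOC)cc1)OC(C)(C)[C@H](O)C2
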